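**Retrosynthetic overview**

1. Feature: every ring is a 1,2,3,5-tetraoxygenated benzene. In ring C (C1–O to ring D, C2–OH, C3–H, C4–O from ring B, C5–H, C6–OH) the C4 aryloxy carbon lies meta to the C2 hydroxyl across the unsubstituted C3, a resorcinol mono-aryl ether flanked by the C1 and C6 oxygens.
2. Key disconnection: ring C is cut into C3–C4 (an ethynyl ether on the C1 oxygen of ring B) and the four carbons C5, C6, C1 and C2 (a diazoketone that gives a 3-methoxy-4-benzyloxy vinylketene). C2–C3 and C4–C5 come from a ketene–alkyne (2+2) addition, C5–C6 from the Wolff shift, C1–C2 from 6π closure.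
3. Ring order: A (purchased) → B → C → D → E → F. The same annulation is repeated, each round followed by O-methylation, debenzylation and ethynylation of the freed central oxygen through its dichlorovinyl ether.
4. The diazoketone comes from methyl methoxyacetate by formylation/O-benzylation, saponification and acylation of diazomethane.
5. End game: hydrogenolysis of the last benzyl ether, then BBr3 cleavage of the twelve methyl ethers.

Key step: step 11

Remark on the chemistry: the target has no stereocentre; the cyclobutenone intermediates are racemic and lose their one stereocentre on ring opening. 2,4,6-Trimethoxyphenol is taken as a purchasable phenol. Dichloroacetylene 11 and vinylketene 15 are transient species that form afresh from 10 and from 8 each time these are used; each carries one number, stands on the Product line of the step in which it first forms (steps 4 and 6), and is referred to by that number in the later rounds.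

Shorthand in names: Ar1O = 2,4,6-trimethoxyphenoxy; Ar2O = 2,6-dimethoxy-4-(Ar1O)phenoxy; Ar3O = 2,6-dimethoxy-4-(Ar2O)phenoxy; Ar4O = 2,6-dimethoxy-4-(Ar3O)phenoxy; Ar5O = 2,6-dimethoxy-4-(Ar4O)phenoxy. Each ArnO is the permethylated n-ring chain ending in the oxygen that lies between two methoxy groups. Full SMILES are in the compound list.

**Route**

Step 1
Reactants: 1 methyl methoxyacetate; 2 methyl formate; 3 benzyl bromide
Product: 5 methyl (Z)-3-(benzyloxy)-2-methoxyprop-2-enoate, via sodium enolate 4 (not isolated)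
Conditions: NaH, THF, 0 °C to rt; then 3, DMF, rt
Reagents that add atoms: none
Why: Crossed Claisen condensation with the non-enolisable formate gives the stabilised sodium formyl enolate, and Williamson-type O-alkylation of this ambident enolate in DMF (its carbon terminus is fully substituted) should give the enol ether with benzyloxy trans to the ester, the favoured push–pull geometry (Z by the priority rules).

Step 2
Reactants: 5 methyl (Z)-3-(benzyloxy)-2-methoxyprop-2-enoate
Product: 6 (Z)-3-(benzyloxy)-2-methoxyprop-2-enoic acid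
Conditions: LiOH, THF/H2O, rt; then 1 M HCl to pH 3, 0 °C
Reagents that add atoms: lithium hydroxide, [Li+].[OH-]
Why: Ester saponification by acyl–oxygen cleavage; 3-alkoxyacrylates are hydrolysed to their acids without loss of the enol ether, and brief cold acidification should leave it intact.

Step 3
Reactants: 6 (Z)-3-(benzyloxy)-2-methoxyprop-2-enoic acid
Product: 8 (Z)-4-(benzyloxy)-1-diazo-3-methoxybut-3-en-2-one, via acyl chloride 7 (not isolated)
Conditions: (COCl)2, DMF (cat.), CH2Cl2, 0 °C to rt, evaporate; then CH2N2 (3 equiv), Et2O, 0 °C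
Reagents that add atoms: diazomethane, C=[N+]=[N-]
Why: Acylation of diazomethane by the acyl chloride (first stage of the Arndt–Eistert sequence), with excess diazomethane scavenging HCl; the trisubstituted, donor-substituted alkene is a poor dipolarophile, so pyrazoline formation should not compete.

Step 4
Reactants: 9 2,4,6-trimethoxyphenol; 10 trichloroethylene
Product: 12 2-[(E)-1,2-dichloroethenoxy]-1,3,5-trimethoxybenzene, via dichloroacetylene 11 (not isolated)
Conditions: K2CO3, DMF, 70 °C, argon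
Reagents that add atoms: none
Why: Base-induced dehydrochlorination of trichloroethylene gives dichloroacetylene, to which the phenoxide adds anti (net vinylic substitution) to give the (E)-dichlorovinyl ether; attack on an sp carbon is not hindered by the two ortho methoxy groups.

Step 5
Reactants: 12 2-[(E)-1,2-dichloroethenoxy]-1,3,5-trimethoxybenzene
Product: 14 2-(ethynyloxy)-1,3,5-trimethoxybenzene, via lithium alkynyl ether 13 (not isolated)
Conditions: n-BuLi (2.3 equiv), THF, −78 to −40 °C; then H2O, −78 °C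
Reagents that add atoms: none
Why: Dehydrochlorination and chlorine–lithium exchange of the dichlorovinyl ether (the standard dichlorovinyl ether route to ynol ethers) give the lithium alkynyl ether, protonated on quench; at −78 °C this should outpace ring lithiation next to the methoxy groups.

Step 6
Reactants: 14 2-(ethynyloxy)-1,3,5-trimethoxybenzene; 8 (Z)-4-(benzyloxy)-1-diazo-3-methoxybut-3-en-2-one
Product: 18 2-(benzyloxy)-3-methoxy-5-(2,4,6-trimethoxyphenoxy)phenol, via vinylketene 15 (not isolated), via cyclobutenone 16 (not isolated), via dienylketene 17 (not isolated)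
Conditions: 8 (1.5 equiv), hν (Pyrex-filtered medium-pressure Hg lamp, >300 nm), ClCH2CH2Cl, rt; then 80 °C
Reagents that add atoms: none
Why: Danheiser benzannulation (photo-Wolff variant): Wolff rearrangement of 8 gives vinylketene 15, which adds (2+2) to the ynol ether to give cyclobutenone 16, and 4π opening to dienylketene 17 followed by 6π closure and enolisation (detailed under step 11) builds ring B on the simplest aryl ethynyl ether with the aryloxy group meta to the new hydroxyl.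

Step 7
Reactants: 18 2-(benzyloxy)-3-methoxy-5-(2,4,6-trimethoxyphenoxy)phenol
Product: 19 2-(benzyloxy)-1,3-dimethoxy-5-(2,4,6-trimethoxyphenoxy)benzene
Conditions: MeI, K2CO3, acetone, reflux
Reagents that add atoms: iodomethane, CI
Why: Williamson methylation of the only phenol caps it, so that after debenzylation only the central oxygen is free for ethynylation.

Step 8
Reactants: 19 2-(benzyloxy)-1,3-dimethoxy-5-(2,4,6-trimethoxyphenoxy)benzene
Product: 20 2,6-dimethoxy-4-(2,4,6-trimethoxyphenoxy)phenol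
Conditions: H2 (1 atm), Pd/C, EtOAc/MeOH, rt
Reagents that add atoms: none
Why: Catalytic hydrogenolysis cleaves the benzyl ether only; aryl methyl ethers and the diaryl ether are inert.

Step 9
Reactants: 20 2,6-dimethoxy-4-(2,4,6-trimethoxyphenoxy)phenol; 10 trichloroethylene
Product: 21 2-[(E)-1,2-dichloroethenoxy]-1,3-dimethoxy-5-(2,4,6-trimethoxyphenoxy)benzene
Conditions: K2CO3, DMF, 70 °C, argon
Reagents that add atoms: none
Why: As in step 4, dichloroacetylene 11 is generated afresh from 10 and trapped by the phenoxide (net vinylic substitution); the reacting oxygen is the only free hydroxyl, and argon protects the electron-rich phenoxide from oxidation.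

Step 10
Reactants: 21 2-[(E)-1,2-dichloroethenoxy]-1,3-dimethoxy-5-(2,4,6-trimethoxyphenoxy)benzene
Product: 23 2-(ethynyloxy)-1,3-dimethoxy-5-(2,4,6-trimethoxyphenoxy)benzene, via lithium alkynyl ether 22 (not isolated)
Conditions: n-BuLi (2.3 equiv), THF, −78 to −40 °C; then H2O, −78 °C
Reagents that add atoms: none
Why: As in step 5, elimination and chlorine–lithium exchange then protonation; low temperature and near-stoichiometric base should limit lithiation of the methoxy-flanked ring positions, and the ynol ether is used at once.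

Step 11
Reactants: 23 2-(ethynyloxy)-1,3-dimethoxy-5-(2,4,6-trimethoxyphenoxy)benzene; 8 (Z)-4-(benzyloxy)-1-diazo-3-methoxybut-3-en-2-one
Product: 26 2-(benzyloxy)-3-methoxy-5-(Ar2O)phenol, via cyclobutenone 24 (not isolated), via dienylketene 25 (not isolated)
Conditions: 8 (1.5 equiv), hν (Pyrex-filtered medium-pressure Hg lamp, >300 nm), ClCH2CH2Cl, rt; then 80 °C
Reagents that add atoms: none
Why: Photolysis of 8 releases N2 with Wolff rearrangement (1,2-shift of the alkenyl group, forming C5–C6) and so regenerates vinylketene 15, the transient already met in step 6, whose carbonyl carbon is attacked by the terminal carbon of ynol ether 23 in a ketene–alkyne (2+2) cycloaddition that forms C2–C3 and C4–C5 and closes the four-membered ring of cyclobutenone 24. Conrotatory 4π electrocyclic opening of 24 (light or heat, reversible) gives dienylketene 25, and thermal disrotatory 6π electrocyclisation forms C1–C2 and closes the six-membered ring C, which aromatises by enolisation to phenol 26. The closest known reaction type is the Danheiser benzannulation in its diazoketone (photo-Wolff) variant with alkoxy- and siloxyalkynes, which gives resorcinol monoethers. No stereocentre is created: the one centre of racemic 24 disappears on ring opening, and the alkene geometry of 8 only places the benzyloxy group on the outside of the closing triene. The step needs regioselectivity in the (2+2) addition, and the oxygen lone pair of the ynol ether secures it by making the terminal carbon the nucleophile, so that the ring B oxygen ends at C4, meta to the new C2 hydroxyl, while the crowded ring B oxygen never has to attack an aromatic carbon. An excess of 8 offsets ketene dimerisation, and brief K2CO3/MeOH treatment of the crude product should cleave any aryl ester formed from 26 and surplus ketene.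

Step 12
Reactants: 26 2-(benzyloxy)-3-methoxy-5-(Ar2O)phenol
Product: 27 2-(benzyloxy)-1,3-dimethoxy-5-(Ar2O)benzene
Conditions: MeI, K2CO3, acetone, reflux
Reagents that add atoms: iodomethane, CI
Why: Williamson methylation of the single phenol, as in step 7.

Step 13
Reactants: 27 2-(benzyloxy)-1,3-dimethoxy-5-(Ar2O)benzene
Product: 28 2,6-dimethoxy-4-(Ar2O)phenol
Conditions: H2 (1 atm), Pd/C, EtOAc/MeOH, rt
Reagents that add atoms: none
Why: Benzyl ether hydrogenolysis, as in step 8.

Step 14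
Reactants: 28 2,6-dimethoxy-4-(Ar2O)phenol; 10 trichloroethylene
Product: 29 2-[(E)-1,2-dichloroethenoxy]-1,3-dimethoxy-5-(Ar2O)benzene
Conditions: K2CO3, DMF, 70 °C, argon
Reagents that add atoms: none
Why: Net vinylic substitution as in step 4, the phenoxide adding to dichloroacetylene 11 generated afresh from 10.

Step 15
Reactants: 29 2-[(E)-1,2-dichloroethenoxy]-1,3-dimethoxy-5-(Ar2O)benzene
Product: 31 2-(ethynyloxy)-1,3-dimethoxy-5-(Ar2O)benzene, via lithium alkynyl ether 30 (not isolated)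
Conditions: n-BuLi (2.3 equiv), THF, −78 to −40 °C; then H2O, −78 °C
Reagents that add atoms: none
Why: Elimination and chlorine–lithium exchange then protonation, as in step 5.

Step 16
Reactants: 31 2-(ethynyloxy)-1,3-dimethoxy-5-(Ar2O)benzene; 8 (Z)-4-(benzyloxy)-1-diazo-3-methoxybut-3-en-2-one
Product: 34 2-(benzyloxy)-3-methoxy-5-(Ar3O)phenol, via cyclobutenone 32 (not isolated), via dienylketene 33 (not isolated)
Conditions: 8 (1.5 equiv), hν (Pyrex-filtered medium-pressure Hg lamp, >300 nm), ClCH2CH2Cl, rt; then 80 °C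
Reagents that add atoms: none
Why: Danheiser benzannulation as in step 11 (Wolff rearrangement of 8 to vinylketene 15, regioselective (2+2) addition, 4π opening, 6π closure) builds ring D; the longer chain is remote from the reacting ethynyl ether.

Step 17
Reactants: 34 2-(benzyloxy)-3-methoxy-5-(Ar3O)phenol
Product: 35 2-(benzyloxy)-1,3-dimethoxy-5-(Ar3O)benzene
Conditions: MeI, K2CO3, acetone, reflux
Reagents that add atoms: iodomethane, CI
Why: Williamson methylation of the single phenol, as in step 7.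

Step 18
Reactants: 35 2-(benzyloxy)-1,3-dimethoxy-5-(Ar3O)benzene
Product: 36 2,6-dimethoxy-4-(Ar3O)phenol
Conditions: H2 (1 atm), Pd/C, EtOAc/MeOH, rt
Reagents that add atoms: none
Why: Benzyl ether hydrogenolysis, as in step 8.

Step 19
Reactants: 36 2,6-dimethoxy-4-(Ar3O)phenol; 10 trichloroethylene
Product: 37 2-[(E)-1,2-dichloroethenoxy]-1,3-dimethoxy-5-(Ar3O)benzene
Conditions: K2CO3, DMF, 70 °C, argon
Reagents that add atoms: none
Why: Net vinylic substitution as in step 4, the phenoxide adding to dichloroacetylene 11 generated afresh from 10.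

Step 20
Reactants: 37 2-[(E)-1,2-dichloroethenoxy]-1,3-dimethoxy-5-(Ar3O)benzene
Product: 39 2-(ethynyloxy)-1,3-dimethoxy-5-(Ar3O)benzene, via lithium alkynyl ether 38 (not isolated)
Conditions: n-BuLi (2.3 equiv), THF, −78 to −40 °C; then H2O, −78 °C
Reagents that add atoms: none
Why: Elimination and chlorine–lithium exchange then protonation, as in step 5.

Step 21
Reactants: 39 2-(ethynyloxy)-1,3-dimethoxy-5-(Ar3O)benzene; 8 (Z)-4-(benzyloxy)-1-diazo-3-methoxybut-3-en-2-one
Product: 42 2-(benzyloxy)-3-methoxy-5-(Ar4O)phenol, via cyclobutenone 40 (not isolated), via dienylketene 41 (not isolated)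
Conditions: 8 (1.5 equiv), hν (Pyrex-filtered medium-pressure Hg lamp, >300 nm), ClCH2CH2Cl, rt; then 80 °C
Reagents that add atoms: none
Why: Danheiser benzannulation as in step 11, with vinylketene 15 again formed from 8 by Wolff rearrangement, builds ring E with the same regiochemical control.

Step 22
Reactants: 42 2-(benzyloxy)-3-methoxy-5-(Ar4O)phenol
Product: 43 2-(benzyloxy)-1,3-dimethoxy-5-(Ar4O)benzene
Conditions: MeI, K2CO3, acetone, reflux
Reagents that add atoms: iodomethane, CI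
Why: Williamson methylation of the single phenol, as in step 7.

Step 23
Reactants: 43 2-(benzyloxy)-1,3-dimethoxy-5-(Ar4O)benzene
Product: 44 2,6-dimethoxy-4-(Ar4O)phenol
Conditions: H2 (1 atm), Pd/C, EtOAc/MeOH, rt
Reagents that add atoms: none
Why: Benzyl ether hydrogenolysis, as in step 8.

Step 24
Reactants: 44 2,6-dimethoxy-4-(Ar4O)phenol; 10 trichloroethylene
Product: 45 2-[(E)-1,2-dichloroethenoxy]-1,3-dimethoxy-5-(Ar4O)benzene
Conditions: K2CO3, DMF, 70 °C, argon
Reagents that add atoms: none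
Why: Net vinylic substitution as in step 4, the phenoxide adding to dichloroacetylene 11 generated afresh from 10.

Step 25
Reactants: 45 2-[(E)-1,2-dichloroethenoxy]-1,3-dimethoxy-5-(Ar4O)benzene
Product: 47 2-(ethynyloxy)-1,3-dimethoxy-5-(Ar4O)benzene, via lithium alkynyl ether 46 (not isolated)
Conditions: n-BuLi (2.3 equiv), THF, −78 to −40 °C; then H2O, −78 °C
Reagents that add atoms: none
Why: Elimination and chlorine–lithium exchange then protonation, as in step 5.

Step 26
Reactants: 47 2-(ethynyloxy)-1,3-dimethoxy-5-(Ar4O)benzene; 8 (Z)-4-(benzyloxy)-1-diazo-3-methoxybut-3-en-2-one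
Product: 50 2-(benzyloxy)-3-methoxy-5-(Ar5O)phenol, via cyclobutenone 48 (not isolated), via dienylketene 49 (not isolated)
Conditions: 8 (1.5 equiv), hν (Pyrex-filtered medium-pressure Hg lamp, >300 nm), ClCH2CH2Cl, rt; then 80 °C
Reagents that add atoms: none
Why: Danheiser benzannulation as in step 11, with vinylketene 15 again formed from 8 by Wolff rearrangement, builds ring F and completes the six-ring skeleton.

Step 27
Reactants: 50 2-(benzyloxy)-3-methoxy-5-(Ar5O)phenol
Product: 51 3-methoxy-5-(Ar5O)benzene-1,2-diol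
Conditions: H2 (1 atm), Pd/C, EtOAc/MeOH, rt
Reagents that add atoms: none
Why: Hydrogenolysis removes the last benzyl group before the Lewis acid step, so that no benzyl cation can alkylate the very electron-rich rings (Friedel–Crafts benzylation avoided).

Step 28
Reactants: 51 3-methoxy-5-(Ar5O)benzene-1,2-diol
Product: 52 5-[2,6-dihydroxy-4-[2,6-dihydroxy-4-[2,6-dihydroxy-4-[2,6-dihydroxy-4-(2,4,6-trihydroxyphenoxy)phenoxy]phenoxy]phenoxy]phenoxy]benzene-1,2,3-triol (CNP0187343.0)
Conditions: BBr3 (about 3 equiv per OMe), CH2Cl2, −78 °C to rt, argon; then H2O, 0 °C; Sephadex LH-20 under argon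
Reagents that add atoms: none
Why: BBr3 ether cleavage (O-coordination, then bromide attack at methyl) removes the twelve methyl groups, while the diaryl ether bonds, with sp2 carbon on both sides of oxygen, are not cleaved; hydrolysis of the aryl borates should release the fourteen hydroxyls.

**Compound list**

1 | methyl methoxyacetate | COCC(=O)OC | starting material
2 | methyl formate | COC=O | starting material
3 | benzyl bromide | BrCc1ccccc1 | starting material
4 | sodium 2,3-dimethoxy-3-oxoprop-1-en-1-olate (sodium enolate, configurationally labile, formed in situ) | COC(=O)C(OC)=C[O-].[Na+] | intermediate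
5 | methyl (Z)-3-(benzyloxy)-2-methoxyprop-2-enoate | COC(=O)/C(OC)=C/OCc1ccccc1 | intermediate
6 | (Z)-3-(benzyloxy)-2-methoxyprop-2-enoic acid | OC(=O)/C(OC)=C/OCc1ccccc1 | intermediate
7 | (Z)-3-(benzyloxy)-2-methoxyprop-2-enoyl chloride (formed in situ) | ClC(=O)/C(OC)=C/OCc1ccccc1 | intermediate
8 | (Z)-4-(benzyloxy)-1-diazo-3-methoxybut-3-en-2-one | [N-]=[N+]=CC(=O)/C(OC)=C/OCc1ccccc1 | intermediate
9 | 2,4,6-trimethoxyphenol | COc1cc(OC)c(O)c(OC)c1 | starting material
10 | trichloroethylene | ClC=C(Cl)Cl | starting material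
11 | dichloroacetylene (formed in situ from 10 in step 4; generated afresh in steps 9, 14, 19 and 24) | ClC#CCl | intermediate
12 | 2-[(E)-1,2-dichloroethenoxy]-1,3,5-trimethoxybenzene | COc1cc(OC)c(O/C(Cl)=C\Cl)c(OC)c1 | intermediate
13 | lithium 2-(2,4,6-trimethoxyphenoxy)ethynide (formed in situ) | COc1cc(OC)c(OC#C[Li])c(OC)c1 | intermediate
14 | 2-(ethynyloxy)-1,3,5-trimethoxybenzene | COc1cc(OC)c(OC#C)c(OC)c1 | intermediate
15 | (Z)-4-(benzyloxy)-3-methoxybuta-1,3-dien-1-one (vinylketene, formed in situ from 8 in step 6; generated afresh in steps 11, 16, 21 and 26) | O=C=C/C(OC)=C/OCc1ccccc1 | intermediate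
16 | racemic 3-(Ar1O)-4-[(Z)-2-(benzyloxy)-1-methoxyethenyl]cyclobut-2-en-1-one (formed in situ) | COc1cc(OC)c(OC2=CC(=O)C2/C(OC)=C/OCc3ccccc3)c(OC)c1 | intermediate
17 | (3E,5Z)-6-(benzyloxy)-5-methoxy-3-(Ar1O)hexa-1,3,5-trien-1-one (formed in situ) | COc1cc(OC)c(O/C(C=C=O)=C/C(OC)=C/OCc2ccccc2)c(OC)c1 | intermediate
18 | 2-(benzyloxy)-3-methoxy-5-(2,4,6-trimethoxyphenoxy)phenol | COc1cc(OC)c(Oc2cc(O)c(OCc3ccccc3)c(OC)c2)c(OC)c1 | intermediate
19 | 2-(benzyloxy)-1,3-dimethoxy-5-(2,4,6-trimethoxyphenoxy)benzene | COc1cc(OC)c(Oc2cc(OC)c(OCc3ccccc3)c(OC)c2)c(OC)c1 | intermediate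
20 | 2,6-dimethoxy-4-(2,4,6-trimethoxyphenoxy)phenol | COc1cc(OC)c(Oc2cc(OC)c(O)c(OC)c2)c(OC)c1 | intermediate
21 | 2-[(E)-1,2-dichloroethenoxy]-1,3-dimethoxy-5-(2,4,6-trimethoxyphenoxy)benzene | COc1cc(OC)c(Oc2cc(OC)c(O/C(Cl)=C\Cl)c(OC)c2)c(OC)c1 | intermediate
22 | lithium 2-(Ar2O)ethynide (formed in situ) | COc1cc(OC)c(Oc2cc(OC)c(OC#C[Li])c(OC)c2)c(OC)c1 | intermediate
23 | 2-(ethynyloxy)-1,3-dimethoxy-5-(2,4,6-trimethoxyphenoxy)benzene (rings A–B ynol ether) | COc1cc(OC)c(Oc2cc(OC)c(OC#C)c(OC)c2)c(OC)c1 | intermediate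
24 | racemic 3-(Ar2O)-4-[(Z)-2-(benzyloxy)-1-methoxyethenyl]cyclobut-2-en-1-one (formed in situ) | COc1cc(OC)c(Oc2cc(OC)c(OC3=CC(=O)C3/C(OC)=C/OCc4ccccc4)c(OC)c2)c(OC)c1 | intermediate
25 | (3E,5Z)-6-(benzyloxy)-5-methoxy-3-(Ar2O)hexa-1,3,5-trien-1-one (formed in situ) | COc1cc(OC)c(Oc2cc(OC)c(O/C(C=C=O)=C/C(OC)=C/OCc3ccccc3)c(OC)c2)c(OC)c1 | intermediate
26 | 2-(benzyloxy)-3-methoxy-5-(Ar2O)phenol (three-ring phenol) | COc1cc(OC)c(Oc2cc(OC)c(Oc3cc(O)c(OCc4ccccc4)c(OC)c3)c(OC)c2)c(OC)c1 | intermediate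
27 | 2-(benzyloxy)-1,3-dimethoxy-5-(Ar2O)benzene | COc1cc(OC)c(Oc2cc(OC)c(Oc3cc(OC)c(OCc4ccccc4)c(OC)c3)c(OC)c2)c(OC)c1 | intermediate
28 | 2,6-dimethoxy-4-(Ar2O)phenol | COc1cc(OC)c(Oc2cc(OC)c(Oc3cc(OC)c(O)c(OC)c3)c(OC)c2)c(OC)c1 | intermediate
29 | 2-[(E)-1,2-dichloroethenoxy]-1,3-dimethoxy-5-(Ar2O)benzene | COc1cc(OC)c(Oc2cc(OC)c(Oc3cc(OC)c(O/C(Cl)=C\Cl)c(OC)c3)c(OC)c2)c(OC)c1 | intermediate
30 | lithium 2-(Ar3O)ethynide (formed in situ) | COc1cc(OC)c(Oc2cc(OC)c(Oc3cc(OC)c(OC#C[Li])c(OC)c3)c(OC)c2)c(OC)c1 | intermediate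
31 | 2-(ethynyloxy)-1,3-dimethoxy-5-(Ar2O)benzene | COc1cc(OC)c(Oc2cc(OC)c(Oc3cc(OC)c(OC#C)c(OC)c3)c(OC)c2)c(OC)c1 | intermediate
32 | racemic 3-(Ar3O)-4-[(Z)-2-(benzyloxy)-1-methoxyethenyl]cyclobut-2-en-1-one (formed in situ) | COc1cc(OC)c(Oc2cc(OC)c(Oc3cc(OC)c(OC4=CC(=O)C4/C(OC)=C/OCc5ccccc5)c(OC)c3)c(OC)c2)c(OC)c1 | intermediate
33 | (3E,5Z)-6-(benzyloxy)-5-methoxy-3-(Ar3O)hexa-1,3,5-trien-1-one (formed in situ) | COc1cc(OC)c(Oc2cc(OC)c(Oc3cc(OC)c(O/C(C=C=O)=C/C(OC)=C/OCc4ccccc4)c(OC)c3)c(OC)c2)c(OC)c1 | intermediate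
34 | 2-(benzyloxy)-3-methoxy-5-(Ar3O)phenol | COc1cc(OC)c(Oc2cc(OC)c(Oc3cc(OC)c(Oc4cc(O)c(OCc5ccccc5)c(OC)c4)c(OC)c3)c(OC)c2)c(OC)c1 | intermediate
35 | 2-(benzyloxy)-1,3-dimethoxy-5-(Ar3O)benzene | COc1cc(OC)c(Oc2cc(OC)c(Oc3cc(OC)c(Oc4cc(OC)c(OCc5ccccc5)c(OC)c4)c(OC)c3)c(OC)c2)c(OC)c1 | intermediate
36 | 2,6-dimethoxy-4-(Ar3O)phenol | COc1cc(OC)c(Oc2cc(OC)c(Oc3cc(OC)c(Oc4cc(OC)c(O)c(OC)c4)c(OC)c3)c(OC)c2)c(OC)c1 | intermediate
37 | 2-[(E)-1,2-dichloroethenoxy]-1,3-dimethoxy-5-(Ar3O)benzene | COc1cc(OC)c(Oc2cc(OC)c(Oc3cc(OC)c(Oc4cc(OC)c(O/C(Cl)=C\Cl)c(OC)c4)c(OC)c3)c(OC)c2)c(OC)c1 | intermediate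
38 | lithium 2-(Ar4O)ethynide (formed in situ) | COc1cc(OC)c(Oc2cc(OC)c(Oc3cc(OC)c(Oc4cc(OC)c(OC#C[Li])c(OC)c4)c(OC)c3)c(OC)c2)c(OC)c1 | intermediate
39 | 2-(ethynyloxy)-1,3-dimethoxy-5-(Ar3O)benzene | COc1cc(OC)c(Oc2cc(OC)c(Oc3cc(OC)c(Oc4cc(OC)c(OC#C)c(OC)c4)c(OC)c3)c(OC)c2)c(OC)c1 | intermediate
40 | racemic 3-(Ar4O)-4-[(Z)-2-(benzyloxy)-1-methoxyethenyl]cyclobut-2-en-1-one (formed in situ) | COc1cc(OC)c(Oc2cc(OC)c(Oc3cc(OC)c(Oc4cc(OC)c(OC5=CC(=O)C5/C(OC)=C/OCc6ccccc6)c(OC)c4)c(OC)c3)c(OC)c2)c(OC)c1 | intermediate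
41 | (3E,5Z)-6-(benzyloxy)-5-methoxy-3-(Ar4O)hexa-1,3,5-trien-1-one (formed in situ) | COc1cc(OC)c(Oc2cc(OC)c(Oc3cc(OC)c(Oc4cc(OC)c(O/C(C=C=O)=C/C(OC)=C/OCc5ccccc5)c(OC)c4)c(OC)c3)c(OC)c2)c(OC)c1 | intermediate
42 | 2-(benzyloxy)-3-methoxy-5-(Ar4O)phenol | COc1cc(OC)c(Oc2cc(OC)c(Oc3cc(OC)c(Oc4cc(OC)c(Oc5cc(O)c(OCc6ccccc6)c(OC)c5)c(OC)c4)c(OC)c3)c(OC)c2)c(OC)c1 | intermediate
43 | 2-(benzyloxy)-1,3-dimethoxy-5-(Ar4O)benzene | COc1cc(OC)c(Oc2cc(OC)c(Oc3cc(OC)c(Oc4cc(OC)c(Oc5cc(OC)c(OCc6ccccc6)c(OC)c5)c(OC)c4)c(OC)c3)c(OC)c2)c(OC)c1 | intermediate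
44 | 2,6-dimethoxy-4-(Ar4O)phenol | COc1cc(OC)c(Oc2cc(OC)c(Oc3cc(OC)c(Oc4cc(OC)c(Oc5cc(OC)c(O)c(OC)c5)c(OC)c4)c(OC)c3)c(OC)c2)c(OC)c1 | intermediate
45 | 2-[(E)-1,2-dichloroethenoxy]-1,3-dimethoxy-5-(Ar4O)benzene | COc1cc(OC)c(Oc2cc(OC)c(Oc3cc(OC)c(Oc4cc(OC)c(Oc5cc(OC)c(O/C(Cl)=C\Cl)c(OC)c5)c(OC)c4)c(OC)c3)c(OC)c2)c(OC)c1 | intermediate
46 | lithium 2-(Ar5O)ethynide (formed in situ) | COc1cc(OC)c(Oc2cc(OC)c(Oc3cc(OC)c(Oc4cc(OC)c(Oc5cc(OC)c(OC#C[Li])c(OC)c5)c(OC)c4)c(OC)c3)c(OC)c2)c(OC)c1 | intermediate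
47 | 2-(ethynyloxy)-1,3-dimethoxy-5-(Ar4O)benzene | COc1cc(OC)c(Oc2cc(OC)c(Oc3cc(OC)c(Oc4cc(OC)c(Oc5cc(OC)c(OC#C)c(OC)c5)c(OC)c4)c(OC)c3)c(OC)c2)c(OC)c1 | intermediate
48 | racemic 3-(Ar5O)-4-[(Z)-2-(benzyloxy)-1-methoxyethenyl]cyclobut-2-en-1-one (formed in situ) | COc1cc(OC)c(Oc2cc(OC)c(Oc3cc(OC)c(Oc4cc(OC)c(Oc5cc(OC)c(OC6=CC(=O)C6/C(OC)=C/OCc7ccccc7)c(OC)c5)c(OC)c4)c(OC)c3)c(OC)c2)c(OC)c1 | intermediate
49 | (3E,5Z)-6-(benzyloxy)-5-methoxy-3-(Ar5O)hexa-1,3,5-trien-1-one (formed in situ) | COc1cc(OC)c(Oc2cc(OC)c(Oc3cc(OC)c(Oc4cc(OC)c(Oc5cc(OC)c(O/C(C=C=O)=C/C(OC)=C/OCc6ccccc6)c(OC)c5)c(OC)c4)c(OC)c3)c(OC)c2)c(OC)c1 | intermediate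
50 | 2-(benzyloxy)-3-methoxy-5-(Ar5O)phenol | COc1cc(OC)c(Oc2cc(OC)c(Oc3cc(OC)c(Oc4cc(OC)c(Oc5cc(OC)c(Oc6cc(O)c(OCc7ccccc7)c(OC)c6)c(OC)c5)c(OC)c4)c(OC)c3)c(OC)c2)c(OC)c1 | intermediate
51 | 3-methoxy-5-(Ar5O)benzene-1,2-diol | COc1cc(OC)c(Oc2cc(OC)c(Oc3cc(OC)c(Oc4cc(OC)c(Oc5cc(OC)c(Oc6cc(O)c(O)c(OC)c6)c(OC)c5)c(OC)c4)c(OC)c3)c(OC)c2)c(OC)c1 | intermediate
52 | 5-[2,6-dihydroxy-4-[2,6-dihydroxy-4-[2,6-dihydroxy-4-[2,6-dihydroxy-4-(2,4,6-trihydroxyphenoxy)phenoxy]phenoxy]phenoxy]phenoxy]benzene-1,2,3-triol (CNP0187343.0) | Oc1cc(O)c(Oc2cc(O)c(Oc3cc(O)c(Oc4cc(O)c(Oc5cc(O)c(Oc6cc(O)c(O)c(O)c6)c(O)c5)c(O)c4)c(O)c3)c(O)c2)c(O)c1 | target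

**Step count**

Total steps: 28. Longest linear sequence: 26 steps (steps 1 to 3, then 6 to 28, from methyl methoxyacetate; the branch from 2,4,6-trimethoxyphenol is 25 steps).

**Steps most likely to fail**

Step 11 (and its repeats in steps 6, 16, 21 and 26). The vinylketene may dimerise or be captured by the product phenol faster than it adds to the only moderately nucleophilic aryl ynol ether, and the terminal ynol ether may polymerise or degrade under irradiation. Fallback: ring C would be attached preformed by a copper-mediated Ullmann ether synthesis. Purchased 4-bromo-2,6-dimethoxyphenol would be benzylated with 3 (K2CO3, DMF, rt) to 2-(benzyloxy)-5-bromo-1,3-dimethoxybenzene F1, and phenol 20 would be coupled with F1 (CuI, picolinic acid, K3PO4, DMSO, 100 °C). This sets out from 20 and returns to the route at 27, bypassing steps 9 to 12, at the price of the hindered C–O coupling that the annulation avoids.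

Step 10 (and its repeats in steps 5, 15, 20 and 25). n-BuLi may lithiate the ring positions flanked by alkoxy groups in competition with the vinylic deprotonation, or the elimination may stop short, giving mixtures that are hard to separate from the labile ynol ether. Fallback: phenol 20 would be formylated (acetic formic anhydride, pyridine, CH2Cl2, 0 °C) to 2,6-dimethoxy-4-(2,4,6-trimethoxyphenoxy)phenyl formate F2. Corey–Fuchs-type dibromo-olefination of the formate carbonyl (CBr4, PPh3, CH2Cl2, 0 °C) would give 2-(2,2-dibromoethenoxy)-1,3-dimethoxy-5-(2,4,6-trimethoxyphenoxy)benzene F3. With n-BuLi (2.2 equiv, THF, −78 °C), bromine–lithium exchange, which is far faster than ring C–H lithiation, followed by Fritsch–Buttenberg–Wiechell-type elimination would give lithium alkynyl ether 22, protonated to 23. This sets out from 20 and returns at 23.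

Step 28. Ether cleavage may stop at partly methylated polyphenols, and the fourteen-fold phenol may oxidise or bind irreversibly to the stationary phase during isolation. Fallback: 51 would be treated with BBr3 as before, the quenched crude product peracetylated (Ac2O, pyridine, DMAP cat., rt) to the tetradecaacetate F4, and F4 purified on silica, where partly methylated congeners separate. Zemplén deacetylation (NaOMe cat., degassed MeOH, argon; acidic ion-exchange resin) would then release 52. This sets out from 51 and returns at 52.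

**Further compounds**

F1 | step 11 | 2-(benzyloxy)-5-bromo-1,3-dimethoxybenzene | COc1cc(Br)cc(OC)c1OCc1ccccc1
F2 | step 10 | 2,6-dimethoxy-4-(2,4,6-trimethoxyphenoxy)phenyl formate | COc1cc(OC)c(Oc2cc(OC)c(OC=O)c(OC)c2)c(OC)c1
F3 | step 10 | 2-(2,2-dibromoethenoxy)-1,3-dimethoxy-5-(2,4,6-trimethoxyphenoxy)benzene | COc1cc(OC)c(Oc2cc(OC)c(OC=C(Br)Br)c(OC)c2)c(OC)c1
F4 | step 28 | tetradecaacetate of 52 | CC(=O)Oc1cc(OC(C)=O)c(Oc2cc(OC(C)=O)c(Oc3cc(OC(C)=O)c(Oc4cc(OC(C)=O)c(Oc5cc(OC(C)=O)c(Oc6cc(OC(C)=O)c(OC(C)=O)c(OC(C)=O)c6)c(OC(C)=O)c5)c(OC(C)=O)c4)c(OC(C)=O)c3)c(OC(C)=O)c2)c(OC(C)=O)c1
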